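**Retrosynthetic overview**

1. Target 14 ⇒ acetylation and Mitsunobu etherification with umbelliferone 12 ⇒ cis-diol 11; the coumarin is bought.
2. 11 ⇒ γ-lactol 9 by closing the C3–C4 bond. The ring holds a bishomoallylic alcohol, C3(OH)–C4H2–C5H2–C6(=CH2), with carbinol and methylidene carbons 1,4 on the six-membered ring. This is the retron of a nickel-catalysed reductive diene–aldehyde coupling, and the cis-1,3 pair C3–O / C1–CH2O can be stored in one five-membered lactol ring (O, CH2, C1, C2, C3).
3. 9 ⇒ lactone 8 (half-reduction) ⇒ lactone 6 (double methylation builds C2).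
4. 6 ⇒ 2(5H)-furanone 5 + dienyl trifluoroborate 4 (from chloroprene 1) by rhodium-catalysed asymmetric 1,4-addition, which sets C1, the only stereocentre carried into the key step.
5. Ring order: oxolanone ring (from 5) → cyclohexane (step 5, the oxolane ring is opened in the same operation) → coumarin attached last.

Key step: step 5

Locants used in the text: C1 = ring CH bearing CH2O, C2 = CMe2, C3 = CH–O, C4 and C5 = ring CH2, C6 = C(=CH2).
Assumption: chloroprene 1 is taken as the commercial stabilised solution and is distilled before use.
Assumption: the sense of induction of (R)-BINAP in step 2 is taken from the behaviour of cyclic enones and unsaturated lactones; should the opposite sense be found, the (S)-ligand is used.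

**Route**

Step 1
Reactants: 1 chloroprene (2-chlorobuta-1,3-diene)
Product: 4 potassium (buta-1,3-dien-2-yl)trifluoroborate, via buta-1,3-dien-2-ylmagnesium chloride 2 (not isolated), via dimethyl buta-1,3-dien-2-ylboronate 3 (not isolated)
Conditions: Mg, ZnCl2 (cat.), BrCH2CH2Br (cat.), THF, reflux; B(OMe)3, −78 °C → rt; aq. KHF2, rt
Reagents that add atoms: magnesium [Mg] (held only in 2); trimethyl borate COB(OC)OC; potassium hydrogen difluoride [K+].[F-].F
Why: Grignard formation from the vinylic chloride, borylation at the 2-position and fluorination with KHF2 should give the bench-stable trifluoroborate salt, which cannot undergo the Diels–Alder dimerisation of the free dienylboronate.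

Step 2
Reactants: 4 potassium (buta-1,3-dien-2-yl)trifluoroborate; 5 2(5H)-furanone (furan-2(5H)-one)
Product: 6 (4R)-4-(buta-1,3-dien-2-yl)oxolan-2-one
Conditions: Rh(acac)(C2H4)2 (3 mol %), (R)-BINAP (3.3 mol %), dioxane/H2O 10:1, 60 °C
Reagents that add atoms: none
Why: Hayashi–Miyaura asymmetric 1,4-addition, in which the alkenylrhodium species formed by transmetalation inserts the butenolide C=C on the face set by (R)-BINAP (expected to give 4R, the future C1) and water releases the product from the rhodium enolate.

Step 3
Reactants: 6 (4R)-4-(buta-1,3-dien-2-yl)oxolan-2-one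
Product: 8 (4S)-4-(buta-1,3-dien-2-yl)-3,3-dimethyloxolan-2-one, via trans-3-methyl lactone 7 (not isolated)
Conditions: LiN(i-Pr)2 (1.1 equiv), THF, −78 °C, then MeI; LiN(i-Pr)2 (1.3 equiv), −78 °C, then MeI, DMPU, −78 → 0 °C
Reagents that add atoms: iodomethane CI
Why: Two successive lithium enolate alkylations should install the gem-dimethyl carbon C2; C4 is not acidic and keeps its configuration (its descriptor changes from R to S by priority only).

Step 4
Reactants: 8 (4S)-4-(buta-1,3-dien-2-yl)-3,3-dimethyloxolan-2-one
Product: 9 (2RS,4S)-4-(buta-1,3-dien-2-yl)-3,3-dimethyloxolan-2-ol (both anomers)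
Conditions: i-Bu2AlH (1.1 equiv), CH2Cl2, −78 °C; aq. KNaC4H4O6 (tartrate) work-up
Reagents that add atoms: none
Why: Half-reduction of a hindered α,α-dimethyl lactone should stop at the aluminium hemiacetalate at −78 °C and give the lactol on work-up, leaving the diene and C4 untouched.

Step 5
Reactants: 9 (2RS,4S)-4-(buta-1,3-dien-2-yl)-3,3-dimethyloxolan-2-ol
Product: 11 (1R,3S)-3-(hydroxymethyl)-2,2-dimethyl-4-methylidenecyclohexan-1-ol, via open-chain hydroxy aldehyde 10 (not isolated)
Conditions: Ni(acac)2 (10 mol %), Et3B (3 equiv), THF, 25–40 °C, N2; aq. NaHCO3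
Reagents that add atoms: none
Why: Proposed new method: Et3B opens lactol 9 to aldehyde 10, held as a seven-membered O-diethylboryl chelate (C1–CH2O–B←O=C3), and zerovalent nickel (formed from the divalent nickel salt Ni(acac)2 and Et3B) joins the s-cis diene and the activated C3=O by oxidative cyclization, so that the C3–C4 bond forms and a five-membered oxanickelacycle carrying the η3-allyl C5–C6–CH2 results; ethyl transfer from boron to nickel, β-hydride elimination (ethylene) and C–H reductive elimination at C5, the allyl carbon inside the oxanickelacycle, then leave the C6 methylidene and the C3 borinate, which is hydrolysed on work-up. The closest known reaction type is the Ni(acac)2/Et3B homoallylation of aldehydes and lactols with 2-substituted 1,3-dienes, which gives bishomoallylic alcohols with hydrogen placed next to the new bond, together with its ring-forming version for dienes tethered at a terminal carbon; a diene tethered through its inner carbon has not been shown. The cyclohexane closes in a 6-endo mode at the vinyl terminus C4, whereas closure at the exocyclic CH2 would be a 5-endo closure whose forming bond would have to lie near the nodal plane of the diene, so the two-atom tether C1–C2 should secure terminus selectivity. The new stereocentre C3 is controlled by C1 through the boron bridge and the half-chair of the forming ring: the C3 oxygen must point to the nickel-bearing face, and the bridge places the C1–CH2O arm pseudoaxial on the same face (a position that also avoids allylic strain with the exocyclic CH2 and one gauche contact with the C2 methyl groups), which should give the cis-1,3 diol (1R,3S) that relaxes to the diequatorial chair. The step thus needs C4-over-CH2 terminus selectivity, 1,2- rather than 1,4-hydrogen delivery and cis face selectivity, secured respectively by the tether length, by the oxanickelacycle that holds C5 and not the exocyclic carbon on nickel, and by the lactol-derived boron bridge.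

Step 6
Reactants: 11 (1R,3S)-3-(hydroxymethyl)-2,2-dimethyl-4-methylidenecyclohexan-1-ol; 12 umbelliferone (7-hydroxy-2H-chromen-2-one)
Product: 13 7-{[(1S,3R)-3-hydroxy-2,2-dimethyl-6-methylidenecyclohexyl]methoxy}-2H-chromen-2-one
Conditions: PPh3, DIAD, THF, 0 °C → rt
Reagents that add atoms: none
Why: Mitsunobu etherification, in which only the primary alcohol gives an alkoxyphosphonium ion that the acidic phenol can displace by SN2, the secondary C3–OH next to the quaternary carbon being inert and no stereocentre being touched.

Step 7
Reactants: 13 7-{[(1S,3R)-3-hydroxy-2,2-dimethyl-6-methylidenecyclohexyl]methoxy}-2H-chromen-2-one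
Product: 14 (1R,3S)-2,2-dimethyl-4-methylidene-3-{[(2-oxo-2H-chromen-7-yl)oxy]methyl}cyclohexyl acetate (target)
Conditions: Ac2O, DMAP (cat.), pyridine, CH2Cl2, rt
Reagents that add atoms: acetic anhydride CC(=O)OC(C)=O
Why: DMAP-catalysed acylation of the remaining equatorial secondary alcohol proceeds with retention at C3, and the coumarin lactone and the aryl ether are stable to these conditions.

**Compound list**

1 | chloroprene (2-chlorobuta-1,3-diene) | C=CC(Cl)=C | starting material
2 | buta-1,3-dien-2-ylmagnesium chloride | C=CC(=C)[Mg]Cl | intermediate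
3 | dimethyl buta-1,3-dien-2-ylboronate | C=CC(=C)B(OC)OC | intermediate
4 | potassium (buta-1,3-dien-2-yl)trifluoroborate | C=CC(=C)[B-](F)(F)F.[K+] | intermediate
5 | 2(5H)-furanone | O=C1OCC=C1 | starting material
6 | (4R)-4-(buta-1,3-dien-2-yl)oxolan-2-one | O=C1OC[C@@H](C(=C)C=C)C1 | intermediate
7 | (3S,4R)-4-(buta-1,3-dien-2-yl)-3-methyloxolan-2-one (trans-3-methyl lactone) | O=C1OC[C@@H](C(=C)C=C)[C@@H]1C | intermediate
8 | (4S)-4-(buta-1,3-dien-2-yl)-3,3-dimethyloxolan-2-one | O=C1OC[C@@H](C(=C)C=C)C1(C)C | intermediate
9 | (2RS,4S)-4-(buta-1,3-dien-2-yl)-3,3-dimethyloxolan-2-ol | OC1OC[C@@H](C(=C)C=C)C1(C)C | intermediate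
10 | (3S)-3-(hydroxymethyl)-2,2-dimethyl-4-methylidenehex-5-enal (open-chain hydroxy aldehyde) | O=CC(C)(C)[C@@H](CO)C(=C)C=C | intermediate
11 | (1R,3S)-3-(hydroxymethyl)-2,2-dimethyl-4-methylidenecyclohexan-1-ol | C=C1CC[C@@H](O)C(C)(C)[C@H]1CO | intermediate
12 | umbelliferone (7-hydroxy-2H-chromen-2-one) | O=c1ccc2ccc(O)cc2o1 | starting material
13 | 7-{[(1S,3R)-3-hydroxy-2,2-dimethyl-6-methylidenecyclohexyl]methoxy}-2H-chromen-2-one | C=C1CC[C@@H](O)C(C)(C)[C@H]1COc1ccc2ccc(=O)oc2c1 | intermediate
14 | (1R,3S)-2,2-dimethyl-4-methylidene-3-{[(2-oxo-2H-chromen-7-yl)oxy]methyl}cyclohexyl acetate | C=C1CC[C@@H](OC(C)=O)C(C)(C)[C@H]1COc1ccc2ccc(=O)oc2c1 | target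

**Totals and risks**

Total step count: 7. Longest linear sequence: 7 steps (from chloroprene 1).

Steps most likely to fail:

1. Step 5 (key step). What may go wrong:
   - ring closure at the exocyclic diene terminus instead of C4;
   - hydrogen delivery in the 1,4-sense, giving the endocyclic alkene;
   - attack on the opposite face at C3 if the boron bridge does not operate — an unbridged oxanickelacycle with the C1 arm pseudoequatorial would favour the trans-diol;
   - nickel-mediated oligomerisation of the diene.

   Fallback (known chemistry, same ring-closing bond), setting out from lactone 8 and returning at diol 11: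
   - Hydroboration of the monosubstituted vinyl group with 9-BBN and oxidation with NaBO3·4H2O should give (4S)-4-(4-hydroxybut-1-en-2-yl)-3,3-dimethyloxolan-2-one F1.
   - Appel iodination (PPh3, I2, imidazole) gives (4S)-4-(4-iodobut-1-en-2-yl)-3,3-dimethyloxolan-2-one F2.
   - Samarium diiodide intramolecular nucleophilic acyl substitution (SmI2, Fe(dbm)3 cat., THF, −30 °C → rt) lets the C4 organosamarium attack the lactone carbonyl C3 and should give (3S)-3-(hydroxymethyl)-2,2-dimethyl-4-methylidenecyclohexan-1-one F3.
   - NaBH4 in MeOH at 0 °C, with axial hydride delivery anti to the axial C2 methyl group as in 4,4-dimethyl-3-oxo terpenoids, should give the equatorial alcohol 11.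

2. Step 2. What may go wrong:
   - isomerisation of the dien-2-yl–rhodium species to an allenylmethyl species before insertion;
   - protodeboronation;
   - Diels–Alder consumption of the electron-rich borato-diene by the butenolide.

   Fallback, setting out from furanone 5 and returning at lactone 8 (the diene is built stepwise from a vinyl group instead of being transferred intact):
   - The same rhodium/(R)-BINAP 1,4-addition with commercial potassium vinyltrifluoroborate should give (4R)-4-ethenyloxolan-2-one F4.
   - Double methylation (LiN(i-Pr)2, MeI, twice) gives (4S)-4-ethenyl-3,3-dimethyloxolan-2-one F5.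
   - Wacker oxidation (PdCl2, CuCl, O2, DMF/H2O) gives (4S)-4-acetyl-3,3-dimethyloxolan-2-one F6.
   - Kinetic enolisation at the methyl group (KN(SiMe3)2, THF, −78 °C) and trapping with PhNTf2 gives 1-[(3S)-4,4-dimethyl-5-oxooxolan-3-yl]ethenyl trifluoromethanesulfonate F7.
   - Stille coupling with tributyl(vinyl)stannane (Pd(PPh3)4, LiCl, THF, 60 °C) gives 8.

3. Step 6. What may go wrong:
   - intramolecular displacement of the activated primary oxygen by the cis C3–OH (cyclodehydration of the 1,4-diol to a bridged ether);
   - slow SN2 at the β-branched primary carbon.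

   Fallback, setting out from diol 11 and returning at target 14 (the order of the two oxygen functionalisations is reversed so that no free hydroxyl is present during etherification):
   - Silylation of the primary alcohol (TBSCl, imidazole, DMF, 0 °C) gives (1R,3S)-3-({[tert-butyl(dimethyl)silyl]oxy}methyl)-2,2-dimethyl-4-methylidenecyclohexan-1-ol F8.
   - Acetylation (Ac2O, DMAP, pyridine) gives (1R,3S)-3-({[tert-butyl(dimethyl)silyl]oxy}methyl)-2,2-dimethyl-4-methylidenecyclohexyl acetate F9.
   - Desilylation (HF·pyridine, THF) gives (1R,3S)-3-(hydroxymethyl)-2,2-dimethyl-4-methylidenecyclohexyl acetate F10.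
   - Mitsunobu etherification of F10 with umbelliferone 12 (PPh3, DIAD, THF) gives 14 directly.

**Further compounds**

F1 | step 5 | (4S)-4-(4-hydroxybut-1-en-2-yl)-3,3-dimethyloxolan-2-one | O=C1OC[C@@H](C(=C)CCO)C1(C)C
F2 | step 5 | (4S)-4-(4-iodobut-1-en-2-yl)-3,3-dimethyloxolan-2-one | O=C1OC[C@@H](C(=C)CCI)C1(C)C
F3 | step 5 | (3S)-3-(hydroxymethyl)-2,2-dimethyl-4-methylidenecyclohexan-1-one | C=C1CCC(=O)C(C)(C)[C@H]1CO
F4 | step 2 | (4R)-4-ethenyloxolan-2-one | O=C1OC[C@@H](C=C)C1
F5 | step 2 | (4S)-4-ethenyl-3,3-dimethyloxolan-2-one | O=C1OC[C@@H](C=C)C1(C)C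
F6 | step 2 | (4S)-4-acetyl-3,3-dimethyloxolan-2-one | O=C1OC[C@@H](C(C)=O)C1(C)C
F7 | step 2 | 1-[(3S)-4,4-dimethyl-5-oxooxolan-3-yl]ethenyl trifluoromethanesulfonate | O=C1OC[C@@H](C(=C)OS(=O)(=O)C(F)(F)F)C1(C)C
F8 | step 6 | (1R,3S)-3-({[tert-butyl(dimethyl)silyl]oxy}methyl)-2,2-dimethyl-4-methylidenecyclohexan-1-ol | C=C1CC[C@@H](O)C(C)(C)[C@H]1CO[Si](C)(C)C(C)(C)C
F9 | step 6 | (1R,3S)-3-({[tert-butyl(dimethyl)silyl]oxy}methyl)-2,2-dimethyl-4-methylidenecyclohexyl acetate | C=C1CC[C@@H](OC(C)=O)C(C)(C)[C@H]1CO[Si](C)(C)C(C)(C)C
F10 | step 6 | (1R,3S)-3-(hydroxymethyl)-2,2-dimethyl-4-methylidenecyclohexyl acetate | C=C1CC[C@@H](OC(C)=O)C(C)(C)[C@H]1CO
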